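**Plan**
Numbering (abietane): ring B = C5–C10 (C7 ketone, C10 quaternary), ring C = C8, C9, C11–C14, C1–C3 = propanoate arm.
Retrosynthesis: ring C is opened at C12–C13, because a hydroxy-p-quinone is the enol of a cyclohex-5-ene-1,2,4-trione (Dieckmann retron). Then C9–C11 (glycolate donor + 2-acyl enone), C8–C14 (acylation of a silyl enol ether), the C1–C2 olefin, and last ring B across C5–C6 and C9–C10 (Diels–Alder).
Enabling feature: the ring-B alkene C8=C9 is flanked by the C7 and C14 carbonyls, so C9 is a doubly activated Michael terminus. Once C9 carries the C11–C12 methoxalyl arm, the alkene holds the C13 methylene and the C12 ester cis and 1,6 to each other.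
Forward: dienal → ring B → propanoate arm → C8 isovaleryl → enone → C9 glycolate → oxidation to the enetrione keto ester → ring C, which appears directly as the free hydroxyquinone.
Stereochemistry: cis C10-methyl/C5-isopropenyl from the E dienophile (suprafacial cycloaddition); absolute configuration from the chiral oxazaborolidinium catalyst; the later centres at C8, C9 and C11 are mixtures that all become sp2.

Key step: step 10

Assumption: the sense of induction in step 3 is taken to follow the usual model for α-substituted enals bound to the protonated oxazaborolidine; if the antipode forms, the (R)-catalyst is used.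

**Route**

Step 1
Reactants: 1 methacrolein; 2 2-(triphenylphosphoranylidene)propanal
Product: 3 (2E)-2,4-dimethylpenta-2,4-dienal
Conditions: PhMe, 80 °C, sealed vessel, excess 1, trace BHT
Reagents that add atoms: none
Why: Wittig olefination with a formyl-stabilised ylide should give the E enal (formyl trans to the new isopropenyl group), the geometry that later places methyl and isopropenyl cis.

Step 2
Reactants: 4 but-3-en-2-one
Product: 5 2-[(triisopropylsilyl)oxy]buta-1,3-diene
Conditions: i-Pr3SiOTf, Et3N, Et2O, 0 °C → rt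
Reagents that add atoms: triisopropylsilyl trifluoromethanesulfonate, CC(C)[Si](OS(=O)(=O)C(F)(F)F)(C(C)C)C(C)C
Why: soft enolisation and O-silylation of the methyl ketone should give the cross-conjugated silyl dienol ether, the standard preparation of a 2-silyloxydiene.

Step 3
Reactants: 3 (2E)-2,4-dimethylpenta-2,4-dienal; 5 2-[(triisopropylsilyl)oxy]buta-1,3-diene
Product: 6 (1R,6S)-1-methyl-6-(prop-1-en-2-yl)-4-[(triisopropylsilyl)oxy]cyclohex-3-ene-1-carbaldehyde
Conditions: (S)-3,3-diphenyl-1-(o-tolyl)tetrahydro-1H,3H-pyrrolo[1,2-c][1,3,2]oxazaborole (20 mol %) activated with HN(SO2CF3)2 (20 mol %), CH2Cl2, −78 → −40 °C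
Reagents that add atoms: none
Why: enantioselective Diels–Alder reaction under cationic oxazaborolidine catalysis should give the "para" adduct (formyl-bearing C10 1,4 to the silyloxy carbon C7), the suprafacial addition turning the E geometry into cis C10-methyl/C5-isopropenyl while the catalyst shields one face of the bound s-trans enal and so fixes both centres.

Step 4
Reactants: 6 aldehyde from step 3; 7 trimethyl phosphonoacetate
Product: 8 methyl (2E)-3-[(1S,6S)-1-methyl-6-(prop-1-en-2-yl)-4-[(triisopropylsilyl)oxy]cyclohex-3-en-1-yl]prop-2-enoate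
Conditions: NaH, THF, 0 °C → rt
Reagents that add atoms: none
Why: Horner–Wadsworth–Emmons olefination of the non-enolisable neopentyl aldehyde should add C2 and C3 of the side arm without touching the silyl enol ether or the stereocentres.

Step 5
Reactants: 8 enoate from step 4
Product: 9 methyl 3-[(1R,6S)-1-methyl-6-(prop-1-en-2-yl)-4-[(triisopropylsilyl)oxy]cyclohex-3-en-1-yl]propanoate
Conditions: Cu(OAc)2·H2O (5 mol %), 1,2-bis(diphenylphosphino)benzene (5 mol %), 1,1,3,3-tetramethyldisiloxane, t-BuOH, PhMe, rt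
Reagents that add atoms: none
Why: copper hydride 1,4-reduction should be selective for the conjugated ester, since the isopropenyl group and the silyl enol ether are not activated towards hydrocupration.

Step 6
Reactants: 9 silyl enol ether from step 5; 10 3-methylbutanoyl chloride
Product: 11 methyl 3-[(1R,2S)-1-methyl-5-(3-methylbutanoyl)-4-oxo-2-(prop-1-en-2-yl)cyclohexyl]propanoate (C8 epimers and enol)
Conditions: ZnCl2 (20 mol %), CH2Cl2/Et2O, 0 °C → rt
Reagents that add atoms: none
Why: Lewis-acid-promoted C-acylation of a silyl enol ether should attach the isovaleryl unit (C14, C13) at C8 only, because the Diels–Alder reaction fixed the enol ether towards C8 and it is far more nucleophilic than the isopropenyl group.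

Step 7
Reactants: 11 β-diketone from step 6
Product: 14 methyl 3-[(1R,6S)-1-methyl-3-(3-methylbutanoyl)-4-oxo-6-(prop-1-en-2-yl)cyclohex-2-en-1-yl]propanoate, via C8 phenylselenide 12 (not isolated), via selenoxide 13 (not isolated)
Conditions: PhSeCl, pyridine, CH2Cl2, 0 °C; then 30 % aq. H2O2, 0 °C → rt
Reagents that add atoms: none
Why: selenenylation of the β-diketone enol at C8 followed by selenoxide syn-elimination should give the 2-acylcyclohex-2-enone, since the only syn β-hydrogens are on C9 and the quaternary C10 blocks dienol formation.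

Step 8
Reactants: 14 2-acyl enone from step 7; 15 methyl 2-[(trimethylsilyl)oxy]acetate
Product: 17 methyl 3-[(1S,6S)-2-(1-hydroxy-2-methoxy-2-oxoethyl)-1-methyl-3-(3-methylbutanoyl)-4-oxo-6-(prop-1-en-2-yl)cyclohexyl]propanoate (mixture at C8, C9, C11), via silyl ether 16 (not isolated)
Conditions: LDA, THF, −78 °C; then 14, −78 → −40 °C; 1 M HCl, THF, 0 °C
Reagents that add atoms: none
Why: Michael addition of an α-silyloxy ester enolate to an alkylidene 1,3-dicarbonyl should form C9–C11, the double activation by the C7 and C14 carbonyls offsetting the neopentyl position, and the acidic work-up cleaves the trimethylsilyl ether; the new centres are not controlled and need not be.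

Step 9
Reactants: 17 α-hydroxy ester from step 8
Product: 20 methyl 3-[(1S,6S)-2-(2-methoxy-2-oxoacetyl)-1-methyl-3-(3-methylbutanoyl)-4-oxo-6-(prop-1-en-2-yl)cyclohex-2-en-1-yl]propanoate, via α-keto ester 18 (not isolated), via C8 chloride 19 (not isolated)
Conditions: DMP (1,1,1-triacetoxy-1,1-dihydro-1,2-benziodoxol-3(1H)-one), CH2Cl2, 0 °C → rt; then NCS, Et3N, −20 → 0 °C; used crude
Reagents that add atoms: none
Why: Dess–Martin oxidation of the secondary α-hydroxy ester, chlorination of the diketone enol at C8 and E1cB loss of HCl through the C9–H (α to the new C11 ketone) should give the tetrasubstituted C8=C9 alkene, all diastereomers of 17 converging on one compound.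

Step 10
Reactants: 20 enetrione keto ester from step 9
Product: 21 methyl 3-[(1S,2S)-7-hydroxy-1-methyl-4,5,8-trioxo-6-(propan-2-yl)-2-(prop-1-en-2-yl)-1,2,3,4,5,8-hexahydronaphthalen-1-yl]propanoate (target)
Conditions: KOt-Bu (2.2 equiv), THF/t-BuOH, −20 °C → rt; then 1 M HCl
Reagents that add atoms: none
Why: tert-butoxide reversibly enolises the isovaleryl ketone at C13, the enolate attacks the methoxalyl ester carbon C12 held cis on C8=C9, and loss of methoxide gives the cyclohex-5-ene-1,2,4-trione, which is deprotonated at once to the 2-hydroxy-1,4-benzoquinone anion, so the sequence is drawn to one product. The closest known reaction type is the Dieckmann/Claisen cyclisation of a ketone enolate onto an oxalyl ester, as in the formation of cyclopentane-1,2,4-triones from ketones and dialkyl oxalates. Ring C closes in a 6-(enolexo)-exo-trig mode. No stereocentre is formed, and C5 and C10 cannot epimerise (C10 quaternary, C5–H not acidic). The step needs C13 to react rather than C6, which the substrate secures because a C6 enolate could only close onto C11 or C12 by placing the C8=C9 alkene at a bridgehead. It also needs Claisen closure at C12 rather than aldol closure at the C11 ketone, which is secured because the five-ring aldol adduct cannot dehydrate and reverts, while the Claisen product leaves the equilibrium as its stabilised anion; the side-arm ester is much less acidic than the C13 ketone position.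

**Compound list**
1 | methacrolein (2-methylprop-2-enal) | C=C(C)C=O | starting material
2 | 2-(triphenylphosphoranylidene)propanal | CC(C=O)=P(c1ccccc1)(c1ccccc1)c1ccccc1 | starting material
3 | (2E)-2,4-dimethylpenta-2,4-dienal | O=C/C(C)=C/C(C)=C | intermediate
4 | but-3-en-2-one | CC(=O)C=C | starting material
5 | 2-[(triisopropylsilyl)oxy]buta-1,3-diene | C=CC(=C)O[Si](C(C)C)(C(C)C)C(C)C | intermediate
6 | (1R,6S)-1-methyl-6-(prop-1-en-2-yl)-4-[(triisopropylsilyl)oxy]cyclohex-3-ene-1-carbaldehyde (methyl and isopropenyl cis) | C=C(C)[C@@H]1CC(O[Si](C(C)C)(C(C)C)C(C)C)=CC[C@@]1(C)C=O | intermediate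
7 | trimethyl phosphonoacetate | COC(=O)CP(=O)(OC)OC | starting material
8 | methyl (2E)-3-[(1S,6S)-1-methyl-6-(prop-1-en-2-yl)-4-[(triisopropylsilyl)oxy]cyclohex-3-en-1-yl]prop-2-enoate | C=C(C)[C@@H]1CC(O[Si](C(C)C)(C(C)C)C(C)C)=CC[C@@]1(C)/C=C/C(=O)OC | intermediate
9 | methyl 3-[(1R,6S)-1-methyl-6-(prop-1-en-2-yl)-4-[(triisopropylsilyl)oxy]cyclohex-3-en-1-yl]propanoate | C=C(C)[C@@H]1CC(O[Si](C(C)C)(C(C)C)C(C)C)=CC[C@@]1(C)CCC(=O)OC | intermediate
10 | 3-methylbutanoyl chloride | CC(C)CC(=O)Cl | starting material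
11 | methyl 3-[(1R,2S)-1-methyl-5-(3-methylbutanoyl)-4-oxo-2-(prop-1-en-2-yl)cyclohexyl]propanoate (C8 epimers and enol) | C=C(C)[C@@H]1CC(=O)C(C(=O)CC(C)C)C[C@@]1(C)CCC(=O)OC | intermediate
12 | methyl 3-[(1R,2S)-1-methyl-5-(3-methylbutanoyl)-4-oxo-5-(phenylselanyl)-2-(prop-1-en-2-yl)cyclohexyl]propanoate (C8 phenylselenide, not isolated) | C=C(C)[C@@H]1CC(=O)C([Se]c2ccccc2)(C(=O)CC(C)C)C[C@@]1(C)CCC(=O)OC | intermediate
13 | selenoxide of 12 (not isolated) | C=C(C)[C@@H]1CC(=O)C([Se](=O)c2ccccc2)(C(=O)CC(C)C)C[C@@]1(C)CCC(=O)OC | intermediate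
14 | methyl 3-[(1R,6S)-1-methyl-3-(3-methylbutanoyl)-4-oxo-6-(prop-1-en-2-yl)cyclohex-2-en-1-yl]propanoate | C=C(C)[C@@H]1CC(=O)C(C(=O)CC(C)C)=C[C@@]1(C)CCC(=O)OC | intermediate
15 | methyl 2-[(trimethylsilyl)oxy]acetate | COC(=O)CO[Si](C)(C)C | starting material
16 | trimethylsilyl ether of 17 (not isolated; mixture at C8, C9, C11) | C=C(C)[C@@H]1CC(=O)C(C(=O)CC(C)C)C(C(O[Si](C)(C)C)C(=O)OC)[C@@]1(C)CCC(=O)OC | intermediate
17 | methyl 3-[(1S,6S)-2-(1-hydroxy-2-methoxy-2-oxoethyl)-1-methyl-3-(3-methylbutanoyl)-4-oxo-6-(prop-1-en-2-yl)cyclohexyl]propanoate (mixture at C8, C9, C11) | C=C(C)[C@@H]1CC(=O)C(C(=O)CC(C)C)C(C(O)C(=O)OC)[C@@]1(C)CCC(=O)OC | intermediate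
18 | methyl 3-[(1S,6S)-2-(2-methoxy-2-oxoacetyl)-1-methyl-3-(3-methylbutanoyl)-4-oxo-6-(prop-1-en-2-yl)cyclohexyl]propanoate (not isolated) | C=C(C)[C@@H]1CC(=O)C(C(=O)CC(C)C)C(C(=O)C(=O)OC)[C@@]1(C)CCC(=O)OC | intermediate
19 | methyl 3-[(1S,6S)-3-chloro-2-(2-methoxy-2-oxoacetyl)-1-methyl-3-(3-methylbutanoyl)-4-oxo-6-(prop-1-en-2-yl)cyclohexyl]propanoate (not isolated) | C=C(C)[C@@H]1CC(=O)C(Cl)(C(=O)CC(C)C)C(C(=O)C(=O)OC)[C@@]1(C)CCC(=O)OC | intermediate
20 | methyl 3-[(1S,6S)-2-(2-methoxy-2-oxoacetyl)-1-methyl-3-(3-methylbutanoyl)-4-oxo-6-(prop-1-en-2-yl)cyclohex-2-en-1-yl]propanoate | C=C(C)[C@@H]1CC(=O)C(C(=O)CC(C)C)=C(C(=O)C(=O)OC)[C@@]1(C)CCC(=O)OC | intermediate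
21 | methyl 3-[(1S,2S)-7-hydroxy-1-methyl-4,5,8-trioxo-6-(propan-2-yl)-2-(prop-1-en-2-yl)-1,2,3,4,5,8-hexahydronaphthalen-1-yl]propanoate | C=C(C)[C@@H]1CC(=O)C2=C(C(=O)C(O)=C(C(C)C)C2=O)[C@@]1(C)CCC(=O)OC | target

Total step count: 10. Longest linear sequence: 9 (steps 1 and 3–10; step 2 prepares the diene).

**Steps most likely to fail**

Step 8. The ester enolate may act as a base towards C6–H of 14, or add reversibly, so that conjugate addition at the neopentyl C9 stays incomplete. The fallback sets out from 14 and uses a neutral inverse-electron-demand hetero-Diels–Alder reaction of the s-cis acyl-enone unit (O=C14–C8=C9) with commercial tris(trimethylsilyloxy)ethylene (PhMe, 60–80 °C, or high pressure). This should give the silyl ortho ester cycloadduct methyl 3-[(5S,6S)-5-methyl-1-(2-methylpropyl)-8-oxo-6-(prop-1-en-2-yl)-3,3,4-tris(trimethylsilyloxy)-4,4a,5,6,7,8-hexahydro-3H-isochromen-5-yl]propanoate F1. Acidic methanolysis (HCl in MeOH, 0 °C → rt) should open the ortho ester to the methyl α-hydroxy ester, and the route is rejoined at 17.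

Step 10. The C13 enolate may be held in the aldol manifold at the C11 ketone, or the enetrione may degrade under base before Claisen closure. The fallback sets out from 20: ketalisation of the most electrophilic ketone (C11, α to the ester) with HC(OMe)3, MeOH and catalytic camphorsulfonic acid should give the dimethyl ketal methyl 3-[(1S,6S)-1-methyl-3-(3-methylbutanoyl)-4-oxo-6-(prop-1-en-2-yl)-2-(1,1,2-trimethoxy-2-oxoethyl)cyclohex-2-en-1-yl]propanoate F2. With the aldol acceptor masked, LiHMDS (THF, −78 → 0 °C) should close ring C by the same C13-to-C12 Claisen condensation to the quinone monoketal methyl 3-[(1S,2S)-7-hydroxy-8,8-dimethoxy-1-methyl-4,5-dioxo-6-(propan-2-yl)-2-(prop-1-en-2-yl)-1,2,3,4,5,8-hexahydronaphthalen-1-yl]propanoate F3. Aqueous trifluoroacetic acid should then release the quinone carbonyl, and the route is rejoined at 21.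

Step 3. The trisubstituted dienal may be too unreactive, the silyloxydiene may add in a stepwise vinylogous (1,6) sense under Lewis acid activation, or facial discrimination may be poor. The fallback sets out from 3 and 5: an uncatalysed, concerted thermal cycloaddition (PhMe, 110 °C, sealed vessel, BHT) should give 6 as the racemate, that is together with its enantiomer (1S,6R)-1-methyl-6-(prop-1-en-2-yl)-4-[(triisopropylsilyl)oxy]cyclohex-3-ene-1-carbaldehyde F4. Preparative chromatography on a chiral stationary phase separates the two, and the route is rejoined at 6.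

Further compounds
F1 | step 8 | methyl 3-[(5S,6S)-5-methyl-1-(2-methylpropyl)-8-oxo-6-(prop-1-en-2-yl)-3,3,4-tris(trimethylsilyloxy)-4,4a,5,6,7,8-hexahydro-3H-isochromen-5-yl]propanoate | C=C(C)[C@@H]1CC(=O)C2=C(CC(C)C)OC(O[Si](C)(C)C)(O[Si](C)(C)C)C(O[Si](C)(C)C)C2[C@@]1(C)CCC(=O)OC
F2 | step 10 | methyl 3-[(1S,6S)-1-methyl-3-(3-methylbutanoyl)-4-oxo-6-(prop-1-en-2-yl)-2-(1,1,2-trimethoxy-2-oxoethyl)cyclohex-2-en-1-yl]propanoate | C=C(C)[C@@H]1CC(=O)C(C(=O)CC(C)C)=C(C(OC)(OC)C(=O)OC)[C@@]1(C)CCC(=O)OC
F3 | step 10 | methyl 3-[(1S,2S)-7-hydroxy-8,8-dimethoxy-1-methyl-4,5-dioxo-6-(propan-2-yl)-2-(prop-1-en-2-yl)-1,2,3,4,5,8-hexahydronaphthalen-1-yl]propanoate | C=C(C)[C@@H]1CC(=O)C2=C(C(OC)(OC)C(O)=C(C(C)C)C2=O)[C@@]1(C)CCC(=O)OC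
F4 | step 3 | (1S,6R)-1-methyl-6-(prop-1-en-2-yl)-4-[(triisopropylsilyl)oxy]cyclohex-3-ene-1-carbaldehyde | C=C(C)[C@H]1CC(O[Si](C(C)C)(C(C)C)C(C)C)=CC[C@]1(C)C=O
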